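## Retrosynthetic overview

1. The ten-membered ring is closed last, at C9–C10, by an intramolecular B-alkyl Suzuki–Miyaura coupling of a terminal vinyl group (via its 9-BBN adduct) with an (E)-2-iodoalkene on the fully esterified seco compound.
2. The C6–C7 bond comes from a chiral-phosphoric-acid-catalysed anti-allylboration of an α,β-epoxy aldehyde with an (E)-γ-isopropylallyl boronate (sets C6 and C7), followed by acetylation.
3. The oxirane (first ring formed) comes from an organocatalytic iminium/chiral-phosphate epoxidation of a β-methyl enal (sets C4 and C5).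
4. The C2–C3 bond comes from a chiral-phosphoric-acid-catalysed propargylation of an achiral enal acetal with a methylallenyl boronate (first stereocentre, C3); the alkyne then gives the (E)-vinyl iodide and C3–OH is angeloylated.
5. Ring order: oxirane, then cyclodecene.

Notation: atom labels C1–C15 follow germacrane numbering of the target (C1=C10 alkene, C3 angelate, C4–C5 epoxide, C6 acetate, C7 isopropyl). TRIP = 3,3′-bis(2,4,6-triisopropylphenyl)-1,1′-binaphthyl-2,2′-diyl hydrogen phosphate.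

Assumption: the facial senses of the TRIP catalysts (Re-face delivery by the (R)-acid in allyl- and allenylborations; sense of the TRIP ammonium salt in the epoxidation) are carried over from simple aldehydes and enals, and the mirror-image catalyst is used if a pilot run shows the opposite sense.

## Route

Step 1
Reactants: 1 2,2-dimethoxyacetaldehyde; 2 2-(triphenyl-λ5-phosphanylidene)propanal
Product: 3 (2E)-4,4-dimethoxy-2-methylbut-2-enal
Conditions: 1 (60 % aq. solution, 1.2 equiv), toluene, 80 °C, 16 h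
Reagents that add atoms: none
Why: Wittig olefination with a stabilised formyl ylide gives the E-trisubstituted enal, which fixes the later C4=C5 geometry (C3 trans to C6) and hence the trans-epoxide.

Step 2
Reactants: 4 but-2-yn-1-ol
Product: 5 but-2-yn-1-yl methyl carbonate
Conditions: ClCO2Me, pyridine, CH2Cl2, 0 °C
Reagents that add atoms: methyl chloroformate, COC(Cl)=O
Why: plain O-acylation (carbonate formation) installs the leaving group for the SN2′ borylation.

Step 3
Reactants: 5 but-2-yn-1-yl methyl carbonate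
Product: 6 2-(buta-2,3-dien-2-yl)-4,4,5,5-tetramethyl-1,3,2-dioxaborolane
Conditions: B2pin2, Cu(O-t-Bu) (10 mol %), Xantphos (10 mol %), THF, 50 °C
Reagents that add atoms: bis(pinacolato)diboron, CC1(C)OB(OC1(C)C)B1OC(C)(C)C(C)(C)O1
Why: copper-catalysed SN2′ borylation of a propargylic carbonate (Ito–Sawamura allenylboronate synthesis) places boron regiospecifically on the methyl-bearing carbon.

Step 4
Reactants: 3 (2E)-4,4-dimethoxy-2-methylbut-2-enal; 6 2-(buta-2,3-dien-2-yl)-4,4,5,5-tetramethyl-1,3,2-dioxaborolane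
Product: 8 (2E,4S)-1,1-dimethoxy-3-methyloct-2-en-6-yn-4-ol, via O-pinacolboryl ether 7 (not isolated)
Conditions: 6 (1.5 equiv), (S)-TRIP (10 mol %), 4 Å MS, toluene, −20 °C; aq. NaHCO3 work-up
Reagents that add atoms: none
Why: chiral-phosphoric-acid-catalysed propargylation (SE2′ allenylboration) through a closed six-membered transition state, in which the acid hydrogen-bonds the boronate oxygen and the formyl C–H; Si-face attack on the aldehyde sets the first stereocentre, C3 (S), and delivers the 2-butynyl chain.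

Step 5
Reactants: 8 (2E,4S)-1,1-dimethoxy-3-methyloct-2-en-6-yn-4-ol
Product: 10 (2E,4S,6E)-7-iodo-1,1-dimethoxy-3-methylocta-2,6-dien-4-ol, via alkenylzirconocene alkoxide 9 (not isolated)
Conditions: Cp2Zr(H)Cl (3 equiv), THF, rt → 45 °C; then I2, 0 °C
Reagents that add atoms: iodine, II
Why: hydrozirconation–iodination: syn addition of Zr–H, with zirconium settling under excess hydride on the less hindered methyl-bearing alkyne carbon (C10), then iodinolysis with retention gives the (E)-2-iodoalkene (the first equivalent of hydride only deprotonates the alcohol).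

Step 6
Reactants: 10 (2E,4S,6E)-7-iodo-1,1-dimethoxy-3-methylocta-2,6-dien-4-ol; 11 angelic acid, (2Z)-2-methylbut-2-enoic acid
Product: 13 (2E,4S,6E)-7-iodo-1,1-dimethoxy-3-methylocta-2,6-dien-4-yl (2Z)-2-methylbut-2-enoate, via mixed anhydride 12 (not isolated)
Conditions: 11 (2 equiv), 2,4,6-Cl3C6H2COCl, Et3N, toluene, rt, 2 h; then 10, 80 °C
Reagents that add atoms: none
Why: Yamaguchi-type mixed-anhydride esterification run without DMAP, the standard way to make angelates without Z→E isomerisation to the tiglate; C3 is untouched.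

Step 7
Reactants: 13 (2E,4S,6E)-7-iodo-1,1-dimethoxy-3-methylocta-2,6-dien-4-yl (2Z)-2-methylbut-2-enoate
Product: 14 (2E,4S,6E)-7-iodo-3-methyl-1-oxoocta-2,6-dien-4-yl (2Z)-2-methylbut-2-enoate
Conditions: TsOH·H2O (10 mol %), acetone–H2O (10:1), 0 °C → rt
Reagents that add atoms: water, O
Why: acid-catalysed hydrolysis of an allylic dimethyl acetal is fast and mild enough to leave the angelate, the vinyl iodide and the E-enal geometry intact.

Step 8
Reactants: 14 (2E,4S,6E)-7-iodo-3-methyl-1-oxoocta-2,6-dien-4-yl (2Z)-2-methylbut-2-enoate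
Product: 15 (1S,3E)-1-[(2R,3S)-3-formyl-2-methyloxiran-2-yl]-4-iodopent-3-en-1-yl (2Z)-2-methylbut-2-enoate
Conditions: [(3,5-(CF3)2C6H3CH2)2NH2]+ (S)-TRIP− (10 mol %), t-BuOOH (1.2 equiv, in decane), t-BuOMe, 0 °C → rt
Reagents that add atoms: tert-butyl hydroperoxide, CC(C)(C)OO
Why: iminium-ion (Weitz–Scheffer-type) epoxidation under asymmetric counteranion-directed catalysis: t-BuOOH adds to the β-carbon (C4) of the iminium paired with the chiral phosphate and the enamine closes the oxirane, giving the trans (4R,5S) epoxide chemoselectively at the enal; the polar Felkin–Anh preference at C3 (angelate anti to the incoming peroxide, H eclipsing the C4 methyl) favours the same 3,4-threo isomer.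

Step 9
Reactants: 16 3-methylbut-1-yne
Product: 17 4,4,5,5-tetramethyl-2-[(1E)-3-methylbut-1-en-1-yl]-1,3,2-dioxaborolane
Conditions: HBpin, Cp2Zr(H)Cl (5 mol %), Et3N (10 mol %), neat, 60 °C, sealed tube
Reagents that add atoms: pinacolborane, CC1(C)OBOC1(C)C
Why: zirconium-catalysed syn, anti-Markovnikov hydroboration of a terminal alkyne gives the pure (E)-alkenylboronate.

Step 10
Reactants: 17 4,4,5,5-tetramethyl-2-[(1E)-3-methylbut-1-en-1-yl]-1,3,2-dioxaborolane
Product: 19 4,4,5,5-tetramethyl-2-[(2E)-4-methylpent-2-en-1-yl]-1,3,2-dioxaborolane, via chloromethyl borate complex 18 (not isolated)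
Conditions: ClCH2I, n-BuLi, THF, −78 °C → rt
Reagents that add atoms: chloroiodomethane, ClCI
Why: Matteson homologation (1,2-metalate shift of the alkenyl group onto CH2 with loss of chloride) inserts one carbon with full retention of the E geometry, giving the (E)-γ-isopropylallyl boronate.

Step 11
Reactants: 15 (1S,3E)-1-[(2R,3S)-3-formyl-2-methyloxiran-2-yl]-4-iodopent-3-en-1-yl (2Z)-2-methylbut-2-enoate; 19 4,4,5,5-tetramethyl-2-[(2E)-4-methylpent-2-en-1-yl]-1,3,2-dioxaborolane
Product: 21 (1S,3E)-1-{(2R,3R)-3-[(1R,2R)-1-hydroxy-2-(propan-2-yl)but-3-en-1-yl]-2-methyloxiran-2-yl}-4-iodopent-3-en-1-yl (2Z)-2-methylbut-2-enoate, via O-pinacolboryl ether 20 (not isolated)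
Conditions: 19 (1.5 equiv), (R)-TRIP (10 mol %), 4 Å MS, toluene, −30 °C; aq. NaHCO3 work-up
Reagents that add atoms: none
Why: chiral-phosphoric-acid-catalysed allylboration through a closed chair transition state: the (E)-boronate gives the 6,7-anti adduct, the (R)-acid directs Re-face attack (C6 R), and this coincides with the Cornforth preference of the α,β-epoxy aldehyde (5,6-erythro, matched), so C6 and C7 are set together (C7 is R here only because vinyl outranks isopropyl; it becomes 7S in the target).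

Step 12
Reactants: 21 (1S,3E)-1-{(2R,3R)-3-[(1R,2R)-1-hydroxy-2-(propan-2-yl)but-3-en-1-yl]-2-methyloxiran-2-yl}-4-iodopent-3-en-1-yl (2Z)-2-methylbut-2-enoate
Product: 22 (1S,3E)-1-{(2R,3R)-3-[(1R,2R)-1-(acetyloxy)-2-(propan-2-yl)but-3-en-1-yl]-2-methyloxiran-2-yl}-4-iodopent-3-en-1-yl (2Z)-2-methylbut-2-enoate
Conditions: Ac2O, pyridine, DMAP (5 mol %), CH2Cl2, 0 °C → rt
Reagents that add atoms: acetic anhydride, CC(=O)OC(C)=O
Why: standard acetylation of the only free hydroxyl; a pre-formed angelate ester is configurationally stable to these conditions.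

Step 13
Reactants: 22 (1S,3E)-1-{(2R,3R)-3-[(1R,2R)-1-(acetyloxy)-2-(propan-2-yl)but-3-en-1-yl]-2-methyloxiran-2-yl}-4-iodopent-3-en-1-yl (2Z)-2-methylbut-2-enoate
Product: 24 (1(10)E,3S,4R,5R,6R,7S)-6-acetoxy-4,5-epoxygermacr-1(10)-en-3-yl (2Z)-2-methylbut-2-enoate (CNP0180504.2), via B-alkyl-9-BBN borane 23 (not isolated)
Conditions: 9-BBN dimer (0.75 equiv), THF, 0 °C → rt; then syringe-pump addition (12 h) into Pd(dppf)Cl2 (20 mol %), AsPh3 (40 mol %), K3PO4 (3 equiv), H2O (10 equiv), DMF–THF, 50 °C, 1 mM final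
Reagents that add atoms: none
Why: Proposed new method: an intramolecular B-alkyl Suzuki–Miyaura coupling used to close a ten-membered (E)-cycloalkene; zerovalent palladium inserts into the C10–I bond with retention, the base-activated primary alkyl group of the 9-BBN borate (formed chemoselectively at the only terminal alkene) transmetalates intramolecularly, and reductive elimination from the eleven-membered divalent palladacycle forges C9–C10 with the E geometry already fixed, the chain being pre-bent by the trans-epoxide and three branched carbons while slow addition suppresses dimers; the closest known reaction types are the intermolecular B-alkyl Suzuki coupling of 2-iodo-2-alkenes and B-alkyl Suzuki macrocyclisations to rings of eleven or more members, not yet shown for a germacrane-size ring.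

## Compound list

1 | 2,2-dimethoxyacetaldehyde | COC(OC)C=O | starting material
2 | 2-(triphenyl-λ5-phosphanylidene)propanal | CC(C=O)=P(c1ccccc1)(c1ccccc1)c1ccccc1 | starting material
3 | (2E)-4,4-dimethoxy-2-methylbut-2-enal | COC(OC)/C=C(\C)C=O | intermediate
4 | but-2-yn-1-ol | CC#CCO | starting material
5 | but-2-yn-1-yl methyl carbonate | CC#CCOC(=O)OC | intermediate
6 | 2-(buta-2,3-dien-2-yl)-4,4,5,5-tetramethyl-1,3,2-dioxaborolane | C=C=C(C)B1OC(C)(C)C(C)(C)O1 | intermediate
7 | O-pinacolboryl ether of 8: 2-{[(2E,4S)-1,1-dimethoxy-3-methyloct-2-en-6-yn-4-yl]oxy}-4,4,5,5-tetramethyl-1,3,2-dioxaborolane | COC(OC)/C=C(\C)[C@@H](OB1OC(C)(C)C(C)(C)O1)CC#CC | intermediate (not isolated)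
8 | (2E,4S)-1,1-dimethoxy-3-methyloct-2-en-6-yn-4-ol | COC(OC)/C=C(\C)[C@@H](O)CC#CC | intermediate
9 | chlorido[(2E,5S,6E)-5-{[chloridobis(cyclopentadienyl)zirconio]oxy}-8,8-dimethoxy-6-methylocta-2,6-dien-2-yl]bis(cyclopentadienyl)zirconium (C10-zirconated alkene carried as its O-zirconium alkoxide) | COC(OC)/C=C(\C)[C@@H](O[Zr](Cl)(C1C=CC=C1)C1C=CC=C1)C/C=C(\C)[Zr](Cl)(C1C=CC=C1)C1C=CC=C1 | intermediate (not isolated)
10 | (2E,4S,6E)-7-iodo-1,1-dimethoxy-3-methylocta-2,6-dien-4-ol | COC(OC)/C=C(\C)[C@@H](O)C/C=C(\C)I | intermediate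
11 | angelic acid, (2Z)-2-methylbut-2-enoic acid | C/C=C(/C)C(=O)O | starting material
12 | (2Z)-2-methylbut-2-enoic 2,4,6-trichlorobenzoic anhydride | C/C=C(/C)C(=O)OC(=O)c1c(Cl)cc(Cl)cc1Cl | intermediate (not isolated)
13 | (2E,4S,6E)-7-iodo-1,1-dimethoxy-3-methylocta-2,6-dien-4-yl (2Z)-2-methylbut-2-enoate | COC(OC)/C=C(\C)[C@@H](OC(=O)/C(C)=C\C)C/C=C(\C)I | intermediate
14 | (2E,4S,6E)-7-iodo-3-methyl-1-oxoocta-2,6-dien-4-yl (2Z)-2-methylbut-2-enoate | O=C/C=C(\C)[C@@H](OC(=O)/C(C)=C\C)C/C=C(\C)I | intermediate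
15 | (1S,3E)-1-[(2R,3S)-3-formyl-2-methyloxiran-2-yl]-4-iodopent-3-en-1-yl (2Z)-2-methylbut-2-enoate | O=C[C@H]1O[C@]1(C)[C@@H](OC(=O)/C(C)=C\C)C/C=C(\C)I | intermediate
16 | 3-methylbut-1-yne | CC(C)C#C | starting material
17 | 4,4,5,5-tetramethyl-2-[(1E)-3-methylbut-1-en-1-yl]-1,3,2-dioxaborolane | CC(C)/C=C/B1OC(C)(C)C(C)(C)O1 | intermediate
18 | lithium (chloromethyl)[(1E)-3-methylbut-1-en-1-yl](pinacolato)borate | [Li+].CC(C)/C=C/[B-]1(CCl)OC(C)(C)C(C)(C)O1 | intermediate (not isolated)
19 | 4,4,5,5-tetramethyl-2-[(2E)-4-methylpent-2-en-1-yl]-1,3,2-dioxaborolane | CC(C)/C=C/CB1OC(C)(C)C(C)(C)O1 | intermediate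
20 | O-pinacolboryl ether of 21 (O–Bpin in place of O–H at C6) | C=C[C@@H](C(C)C)[C@@H](OB2OC(C)(C)C(C)(C)O2)[C@H]1O[C@]1(C)[C@@H](OC(=O)/C(C)=C\C)C/C=C(\C)I | intermediate (not isolated)
21 | (1S,3E)-1-{(2R,3R)-3-[(1R,2R)-1-hydroxy-2-(propan-2-yl)but-3-en-1-yl]-2-methyloxiran-2-yl}-4-iodopent-3-en-1-yl (2Z)-2-methylbut-2-enoate | C=C[C@@H](C(C)C)[C@@H](O)[C@H]1O[C@]1(C)[C@@H](OC(=O)/C(C)=C\C)C/C=C(\C)I | intermediate
22 | (1S,3E)-1-{(2R,3R)-3-[(1R,2R)-1-(acetyloxy)-2-(propan-2-yl)but-3-en-1-yl]-2-methyloxiran-2-yl}-4-iodopent-3-en-1-yl (2Z)-2-methylbut-2-enoate | C=C[C@@H](C(C)C)[C@@H](OC(C)=O)[C@H]1O[C@]1(C)[C@@H](OC(=O)/C(C)=C\C)C/C=C(\C)I | intermediate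
23 | 9-{(3S,4R)-4-acetoxy-4-[(2R,3R)-3-{(1S,3E)-4-iodo-1-[(2Z)-2-methylbut-2-enoyloxy]pent-3-en-1-yl}-3-methyloxiran-2-yl]-3-(propan-2-yl)butyl}-9-borabicyclo[3.3.1]nonane (boron on C9) | B1(CC[C@@H](C(C)C)[C@@H](OC(C)=O)[C@H]3O[C@]3(C)[C@@H](OC(=O)/C(C)=C\C)C/C=C(\C)I)C2CCCC1CCC2 | intermediate (not isolated)
24 | (1(10)E,3S,4R,5R,6R,7S)-6-acetoxy-4,5-epoxygermacr-1(10)-en-3-yl (2Z)-2-methylbut-2-enoate (CNP0180504.2) | C/C=C(/C)C(=O)O[C@H]1C/C=C(\C)CC[C@@H](C(C)C)[C@@H](OC(C)=O)[C@H]2O[C@]12C | target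

## Step count and risk

Total steps: 13. Longest linear sequence: 10 (steps 2, 3, 4, 5, 6, 7, 8, 11, 12, 13, from but-2-yn-1-ol).

Steps most likely to fail:

1. Step 13 (new macrocyclisation). Risks are oligomerisation, β-hydride loss or proto-deboronation instead of closure of the strained ring, and partial ester hydrolysis by the base. Fallback with known chemistry, setting out from 22 and returning at 24: 22 is vinylated at C10 with potassium vinyltrifluoroborate (Pd(dppf)Cl2, Cs2CO3, THF–H2O, 65 °C) to give (1S,3E)-1-{(2R,3R)-3-[(1R,2R)-1-(acetyloxy)-2-(propan-2-yl)but-3-en-1-yl]-2-methyloxiran-2-yl}-4-methylhexa-3,5-dien-1-yl (2Z)-2-methylbut-2-enoate F1. Ring-closing metathesis between its two terminal vinyl groups (second-generation Grubbs catalyst, (H2IMes)(PCy3)Cl2Ru=CHPh, toluene, 1 mM, 60 °C) gives the ten-membered (1(10)E,8Z)-8,9-didehydro analogue of the target F2. Chemoselective diimide reduction of the disubstituted C8=C9 bond (2-nitrobenzenesulfonyl hydrazide, Et3N, CH2Cl2, rt) then gives 24.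

2. Step 8 (iminium epoxidation of a hindered γ-acyloxy enal). Risks are slow iminium formation at the β,β-disubstituted centre, and dienamine formation that would scramble C3 or the alkene geometry. Fallback, setting out from 14 and returning at 15: Luche reduction (NaBH4, CeCl3·7H2O, MeOH, −40 °C) gives (2E,4S,6E)-1-hydroxy-7-iodo-3-methylocta-2,6-dien-4-yl (2Z)-2-methylbut-2-enoate F3. Sharpless asymmetric epoxidation (Ti(OiPr)4, D-(−)-diethyl tartrate, t-BuOOH, 4 Å MS, CH2Cl2, −20 °C; reagent-controlled, the enantiomeric series to that obtained from geraniol with the L-tartrate) gives (1S,3E)-1-[(2R,3R)-3-(hydroxymethyl)-2-methyloxiran-2-yl]-4-iodopent-3-en-1-yl (2Z)-2-methylbut-2-enoate F4. Dess–Martin oxidation (NaHCO3, CH2Cl2) returns 15.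

3. Step 11 (catalytic allylboration of an α,β-epoxy aldehyde with a bulky γ-isopropyl boronate). Risks are low rate and acid-induced epoxide opening. Fallback with a stoichiometric chiral reagent, setting out from 19 (and 15) and returning at 21: 19 is converted with KHF2 (MeOH–H2O) into potassium trifluoro[(2E)-4-methylpent-2-en-1-yl]borate F5, and this with Me3SiCl and diisopropyl D-tartrate (MeCN, rt) into the Roush-type reagent diisopropyl (4S,5S)-2-[(2E)-4-methylpent-2-en-1-yl]-1,3,2-dioxaborolane-4,5-dicarboxylate F6. F6 adds to 15 without catalyst (toluene, 4 Å MS, −78 °C) through the same chair transition state; the (S,S)-tartrate selects the Re face, matched with the Cornforth bias, and aqueous work-up gives 21.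

Further compounds
F1 | step 13 | (1S,3E)-1-{(2R,3R)-3-[(1R,2R)-1-(acetyloxy)-2-(propan-2-yl)but-3-en-1-yl]-2-methyloxiran-2-yl}-4-methylhexa-3,5-dien-1-yl (2Z)-2-methylbut-2-enoate | C=C[C@@H](C(C)C)[C@@H](OC(C)=O)[C@H]1O[C@]1(C)[C@@H](OC(=O)/C(C)=C\C)C/C=C(\C)C=C
F2 | step 13 | (1(10)E,3S,4R,5R,6R,7R,8Z)-6-acetoxy-4,5-epoxygermacra-1(10),8-dien-3-yl (2Z)-2-methylbut-2-enoate | C/C=C(/C)C(=O)O[C@H]1C/C=C(\C)/C=C\[C@@H](C(C)C)[C@@H](OC(C)=O)[C@H]2O[C@]12C
F3 | step 8 | (2E,4S,6E)-1-hydroxy-7-iodo-3-methylocta-2,6-dien-4-yl (2Z)-2-methylbut-2-enoate | OC/C=C(\C)[C@@H](OC(=O)/C(C)=C\C)C/C=C(\C)I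
F4 | step 8 | (1S,3E)-1-[(2R,3R)-3-(hydroxymethyl)-2-methyloxiran-2-yl]-4-iodopent-3-en-1-yl (2Z)-2-methylbut-2-enoate | OC[C@H]1O[C@]1(C)[C@@H](OC(=O)/C(C)=C\C)C/C=C(\C)I
F5 | step 11 | potassium trifluoro[(2E)-4-methylpent-2-en-1-yl]borate | [K+].CC(C)/C=C/C[B-](F)(F)F
F6 | step 11 | diisopropyl (4S,5S)-2-[(2E)-4-methylpent-2-en-1-yl]-1,3,2-dioxaborolane-4,5-dicarboxylate | CC(C)/C=C/CB1O[C@@H]([C@H](O1)C(=O)OC(C)C)C(=O)OC(C)C
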